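Assumption: (+)-gallocatechin (2R,3S, single enantiomer) is bought and is the only chiral material used; rings are lettered A/B/C in the upper unit and D/E/F in the lower unit.

**Retrosynthetic overview**
- Target ⇒ global hydrogenolysis of a decabenzyl ether that carries a bromine blocking group at C8 of ring D.
- Interflavan C4–C6 bond ⇒ anti opening of a 2,3-trans flav-3-ene oxide by C6 of 8-bromo-hexa-O-benzyl-(+)-gallocatechin (C8 blocked, so only C6 can react).
- Ring C ⇒ oxa-6π electrocyclization of an o-quinone methide (1-oxatriene) released from a reduced 2'-hydroxychalcone; chalcone ⇒ aldol of an acetophenone and an aldehyde.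
- Ring order: rings D, E, F are bought intact; rings A and B are bought as arenes; ring C is the only ring made, before the two halves are joined.

**Route**

Step 1
Reactants: 1 (+)-gallocatechin, (2R,3S)-2-(3,4,5-trihydroxyphenyl)chromane-3,5,7-triol
Product: 2 (2R,3S)-3,5,7-tris(benzyloxy)-2-[3,4,5-tris(benzyloxy)phenyl]chromane (hexa-O-benzyl-(+)-gallocatechin)
Conditions: BnBr (7 equiv), NaH (7 equiv), Bu4NI (cat.), degassed DMF, −40 °C → rt, argon
Reagents that add atoms: benzyl bromide, BrCc1ccccc1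
Why: Williamson etherification of the five phenoxides and the secondary alkoxide at low temperature caps every hydroxyl without touching C2 or C3, which are bought with 1 and stay (2R,3S).

Step 2
Reactants: 2 hexa-O-benzyl-(+)-gallocatechin
Product: 3 (2R,3S)-8-bromo-3,5,7-tris(benzyloxy)-2-[3,4,5-tris(benzyloxy)phenyl]chromane
Conditions: NBS (1.0 equiv), CH2Cl2, −78 → 0 °C, dark
Reagents that add atoms: N-bromosuccinimide, O=C1CCC(=O)N1Br
Why: Electrophilic aromatic bromination of the phloroglucinol-type ring D goes to the less hindered C8, which blocks the more reactive site and leaves C6 as the only free ring-D position; no stereocentre is involved.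

Step 3
Reactants: 4 1-[4-(benzyloxy)-2-hydroxyphenyl]ethan-1-one; 5 3,4,5-tris(benzyloxy)benzaldehyde
Product: 6 (E)-1-[4-(benzyloxy)-2-hydroxyphenyl]-3-[3,4,5-tris(benzyloxy)phenyl]prop-2-en-1-one (2'-hydroxychalcone)
Conditions: KOH (50% aq.), EtOH/THF, rt, 36 h; then aq. HCl
Reagents that add atoms: none
Why: Claisen–Schmidt (crossed aldol) condensation of the methyl ketone with the non-enolisable aldehyde gives the E-enone by E1cB dehydration; no stereocentre is formed.

Step 4
Reactants: 6 2'-hydroxychalcone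
Product: 9 racemic 7-(benzyloxy)-2-[3,4,5-tris(benzyloxy)phenyl]-2H-chromene, via allylic alcohol 7 (not isolated), via o-quinone methide 8 (not isolated)
Conditions: NaBH4, CeCl3·7H2O, MeOH/THF, 0 °C; aq. work-up; crude alcohol, pyridinium p-toluenesulfonate (cat.), CH2Cl2, rt
Reagents that add atoms: none
Why: Luche 1,2-reduction gives allylic alcohol 7, acid-induced loss of water gives the o-quinone methide 8 (a 1-oxatriene), and thermal disrotatory oxa-6π electrocyclization closes ring C, creating C2 as a racemate because the oxatriene is achiral.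

Step 5
Reactants: 9 racemic 2H-chromene (2 equiv); 3 8-bromo-hexa-O-benzyl-(+)-gallocatechin (1 equiv)
Product: 11 (2R,3S,4S)-7-(benzyloxy)-4-{(2R,3S)-3,5,7-tris(benzyloxy)-8-bromo-2-[3,4,5-tris(benzyloxy)phenyl]chroman-6-yl}-2-[3,4,5-tris(benzyloxy)phenyl]chroman-3-ol, via trans-epoxide 10 (not isolated)
Conditions: DMDO (acetone solution, 1.05 equiv per 9), CH2Cl2, −78 → −40 °C; volatiles removed at −40 °C; then 3, BF3·OEt2 (cat.), CH2Cl2, −78 → −40 °C; chromatography
Reagents that add atoms: dimethyldioxirane, CC1(C)OO1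
Why: Epoxidation by DMDO occurs anti to the 2-aryl group (C3 set by C2) and the Lewis-acid-promoted Friedel–Crafts opening of the benzylic epoxide by C6 of 3 occurs mainly anti to the oxirane oxygen (C4 set by C3), giving the 2,3-trans-3,4-trans unit, but because 9 is racemic and 3 is one enantiomer the product forms about 1:1 with the diastereomer carrying the mirror-image upper unit, which is removed by chromatography together with minor 3,4-cis material.

Step 6
Reactants: 11 protected, brominated dimer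
Product: 12 robinetinidol-(4α→6)-gallocatechin, (2R,3S,4S)-2-(3,4,5-trihydroxyphenyl)-4-[(2R,3S)-3,5,7-trihydroxy-2-(3,4,5-trihydroxyphenyl)chroman-6-yl]chromane-3,7-diol
Conditions: H2 (1 atm), Pd(OH)2/C, Et3N (2 equiv), THF/MeOH/H2O, rt; filtration under argon; Sephadex LH-20
Reagents that add atoms: none
Why: Palladium-catalysed hydrogenolysis cleaves the ten benzyl ethers and the aryl C–Br bond in one operation under conditions that leave the five stereocentres and the acid-robust 5-deoxy interflavan bond untouched.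

**Compound list**

1 | (+)-gallocatechin, (2R,3S)-2-(3,4,5-trihydroxyphenyl)chromane-3,5,7-triol | c1c(O)cc2c(c1O)C[C@H](O)[C@@H](c1cc(O)c(O)c(O)c1)O2 | starting material

2 | (2R,3S)-3,5,7-tris(benzyloxy)-2-[3,4,5-tris(benzyloxy)phenyl]chromane | c1c(OCc3ccccc3)cc2c(c1OCc3ccccc3)C[C@H](OCc3ccccc3)[C@@H](c1cc(OCc3ccccc3)c(OCc3ccccc3)c(OCc3ccccc3)c1)O2 | intermediate

3 | (2R,3S)-8-bromo-3,5,7-tris(benzyloxy)-2-[3,4,5-tris(benzyloxy)phenyl]chromane | c1c(OCc3ccccc3)c(Br)c2c(c1OCc3ccccc3)C[C@H](OCc3ccccc3)[C@@H](c1cc(OCc3ccccc3)c(OCc3ccccc3)c(OCc3ccccc3)c1)O2 | intermediate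

4 | 1-[4-(benzyloxy)-2-hydroxyphenyl]ethan-1-one | CC(=O)c1ccc(OCc2ccccc2)cc1O | starting material

5 | 3,4,5-tris(benzyloxy)benzaldehyde | O=Cc1cc(OCc2ccccc2)c(OCc2ccccc2)c(OCc2ccccc2)c1 | starting material

6 | (E)-1-[4-(benzyloxy)-2-hydroxyphenyl]-3-[3,4,5-tris(benzyloxy)phenyl]prop-2-en-1-one | O=C(/C=C/c1cc(OCc2ccccc2)c(OCc2ccccc2)c(OCc2ccccc2)c1)c1ccc(OCc2ccccc2)cc1O | intermediate

7 | racemic (E)-1-[4-(benzyloxy)-2-hydroxyphenyl]-3-[3,4,5-tris(benzyloxy)phenyl]prop-2-en-1-ol (not isolated) | OC(/C=C/c1cc(OCc2ccccc2)c(OCc2ccccc2)c(OCc2ccccc2)c1)c1ccc(OCc2ccccc2)cc1O | intermediate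

8 | 3-(benzyloxy)-6-{(E)-3-[3,4,5-tris(benzyloxy)phenyl]prop-2-en-1-ylidene}cyclohexa-2,4-dien-1-one, o-quinone methide, exocyclic geometry not fixed (not isolated) | O=C1C=C(OCc2ccccc2)C=CC1=C/C=C/c1cc(OCc2ccccc2)c(OCc2ccccc2)c(OCc2ccccc2)c1 | intermediate

9 | racemic 7-(benzyloxy)-2-[3,4,5-tris(benzyloxy)phenyl]-2H-chromene | c3ccccc3COc1ccc2c(c1)OC(c1cc(OCc3ccccc3)c(OCc3ccccc3)c(OCc3ccccc3)c1)C=C2 | intermediate

10 | racemic 7-(benzyloxy)-3,4-epoxy-2-[3,4,5-tris(benzyloxy)phenyl]chromane, oxirane oxygen anti to the 2-aryl group; the enantiomer drawn leads to 11 (not isolated) | c3ccccc3COc1ccc2c(c1)O[C@H](c1cc(OCc3ccccc3)c(OCc3ccccc3)c(OCc3ccccc3)c1)[C@H]4O[C@@H]24 | intermediate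

11 | (2R,3S,4S)-7-(benzyloxy)-4-{(2R,3S)-3,5,7-tris(benzyloxy)-8-bromo-2-[3,4,5-tris(benzyloxy)phenyl]chroman-6-yl}-2-[3,4,5-tris(benzyloxy)phenyl]chroman-3-ol | c3ccccc3COc1ccc2c(c1)O[C@H](c1cc(OCc3ccccc3)c(OCc3ccccc3)c(OCc3ccccc3)c1)[C@@H](O)[C@@H]2c4c(OCc3ccccc3)c(Br)c5c(c4OCc3ccccc3)C[C@H](OCc3ccccc3)[C@@H](c4cc(OCc3ccccc3)c(OCc3ccccc3)c(OCc3ccccc3)c4)O5 | intermediate

12 | robinetinidol-(4α→6)-gallocatechin, (2R,3S,4S)-2-(3,4,5-trihydroxyphenyl)-4-[(2R,3S)-3,5,7-trihydroxy-2-(3,4,5-trihydroxyphenyl)chroman-6-yl]chromane-3,7-diol | Oc1ccc2c(c1)O[C@H](c1cc(O)c(O)c(O)c1)[C@@H](O)[C@@H]2c1c(O)cc2c(c1O)C[C@H](O)[C@@H](c1cc(O)c(O)c(O)c1)O2 | target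

**Totals and risks**

Total step count: 6. Longest linear sequence: 4 steps (4/5 → 6 → 9 → 11 → 12, or 1 → 2 → 3 → 11 → 12).

Step 5 is the most likely to fail. The 7-alkoxychromene oxide 10 is very acid-labile and may rearrange or oligomerise before C6 of 3 attacks, and the two trans diastereomers differ only in the sense of the upper unit and must be separated. The fallback sets out from 9. Catalytic OsO4 with N-methylmorpholine N-oxide in acetone/water dihydroxylates anti to the 2-aryl group and gives the isolable racemic 2,3-trans-3,4-cis-7-(benzyloxy)-2-[3,4,5-tris(benzyloxy)phenyl]chromane-3,4-diol F1. Treating F1 and 3 with BF3·OEt2 in CH2Cl2 at −78 °C ionises the benzylic 4-hydroxyl to a cation stabilised by the para 7-oxygen; C6 of 3 adds trans to the 3-hydroxyl and the route is rejoined at 11. If the benzylated diastereomers cannot be separated, both are taken through step 6 and separated as free phenols on Sephadex LH-20 or by reversed-phase HPLC.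

Step 4 is the second risk, because of competing conjugate reduction of the enone and the acid and air sensitivity of the chromene. The fallback sets out from 6. NaOAc in refluxing EtOH closes ring C by 6-endo oxa-Michael addition to the racemic 7-(benzyloxy)-2-[3,4,5-tris(benzyloxy)phenyl]chroman-4-one F2. NaBH4 in MeOH/THF then gives the racemic 7-(benzyloxy)-2-[3,4,5-tris(benzyloxy)phenyl]chroman-4-ol F3, and dehydration with catalytic p-toluenesulfonic acid in warm toluene returns to 9.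

Step 6 is the third risk, through incomplete removal of ten benzyl groups, catalyst poisoning by bromide, or hydrogenolysis of the benzylic C2–O bonds. The fallback sets out from 11. Radical hydrodebromination with Bu3SnH and AIBN in toluene at 80 °C gives the bromine-free decabenzyl ether (2R,3S,4S)-7-(benzyloxy)-4-{(2R,3S)-3,5,7-tris(benzyloxy)-2-[3,4,5-tris(benzyloxy)phenyl]chroman-6-yl}-2-[3,4,5-tris(benzyloxy)phenyl]chroman-3-ol F4. BCl3 with pentamethylbenzene as cation scavenger in CH2Cl2 at −78 °C then cleaves all benzyl ethers and returns to 12.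

**Further compounds**

F1 | step 5 | racemic 2,3-trans-3,4-cis-7-(benzyloxy)-2-[3,4,5-tris(benzyloxy)phenyl]chromane-3,4-diol (enantiomer drawn leads to 11) | c3ccccc3COc1ccc2c(c1)O[C@H](c1cc(OCc3ccccc3)c(OCc3ccccc3)c(OCc3ccccc3)c1)[C@@H](O)[C@H]2O

F2 | step 4 | racemic 7-(benzyloxy)-2-[3,4,5-tris(benzyloxy)phenyl]chroman-4-one | O=C1CC(c2cc(OCc3ccccc3)c(OCc3ccccc3)c(OCc3ccccc3)c2)Oc2cc(OCc3ccccc3)ccc12

F3 | step 4 | racemic 7-(benzyloxy)-2-[3,4,5-tris(benzyloxy)phenyl]chroman-4-ol | OC1CC(c2cc(OCc3ccccc3)c(OCc3ccccc3)c(OCc3ccccc3)c2)Oc2cc(OCc3ccccc3)ccc12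

F4 | step 6 | (2R,3S,4S)-7-(benzyloxy)-4-{(2R,3S)-3,5,7-tris(benzyloxy)-2-[3,4,5-tris(benzyloxy)phenyl]chroman-6-yl}-2-[3,4,5-tris(benzyloxy)phenyl]chroman-3-ol | c3ccccc3COc1ccc2c(c1)O[C@H](c1cc(OCc3ccccc3)c(OCc3ccccc3)c(OCc3ccccc3)c1)[C@@H](O)[C@@H]2c4c(OCc3ccccc3)cc5c(c4OCc3ccccc3)C[C@H](OCc3ccccc3)[C@@H](c4cc(OCc3ccccc3)c(OCc3ccccc3)c(OCc3ccccc3)c4)O5
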